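The route rests on disconnecting the O1–C2 bond of ring C. In the target, C2 is a benzylic ether carbon bearing ring B, and its oxygen is trans to the C3 hydroxyl beside the C4 ketone: exactly what remains when a phenol opens a trans epoxide. In one operation, acid frees the C8a phenol of an (αR,βS)-chalcone epoxide, which attacks C2 with inversion, closing ring C, setting C2 and unveiling the C3 hydroxyl. The precursor is a 2'-methoxymethoxy-4',6'-dimethoxychalcone epoxide that already carries the (R)-1-arylethyl group on ring A and benzyl ethers on both outer phenols; the O5 methyl blocks the rival phenol and is removed last by chelation-controlled cleavage.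

Key step: step 9

Assumption: poly-L-leucine is taken to give the (αR,βS)-epoxide of 12, as it does with simple chalcones, and the antipode of the iridium P,N ligand in step 5 is the one that a short screen shows to deliver the (R)-diarylethane.

Step 1
Reactants: 1 4-hydroxy-2,6-dimethoxybenzaldehyde
Product: 2 2,6-dimethoxy-4-(methoxymethoxy)benzaldehyde
Conditions: NaH, MOMCl, DMF, 0 °C → rt
Reagents that add atoms: chloromethyl methyl ether, COCCl
Why: Williamson-type O-alkylation of the acidic para-formyl phenoxide with chloromethyl methyl ether installs the acetal that later directs ring lithiation and serves as the acid-labile trigger of the key step.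

Step 2
Reactants: 3 1-(benzyloxy)-4-bromobenzene; 2 2,6-dimethoxy-4-(methoxymethoxy)benzaldehyde
Product: 5 racemic [4-(benzyloxy)phenyl][2,6-dimethoxy-4-(methoxymethoxy)phenyl]methanol, via [4-(benzyloxy)phenyl]lithium 4 (not isolated)
Conditions: n-BuLi, THF, −78 °C; then 2, −78 → 0 °C; H2O
Reagents that add atoms: none
Why: Bromine–lithium exchange followed by 1,2-addition of the aryllithium to the aldehyde is a standard entry to diarylmethanols; the carbinol centre is formed racemic and is erased by the oxidation that follows.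

Step 3
Reactants: 5 racemic [4-(benzyloxy)phenyl][2,6-dimethoxy-4-(methoxymethoxy)phenyl]methanol
Product: 6 [4-(benzyloxy)phenyl][2,6-dimethoxy-4-(methoxymethoxy)phenyl]methanone
Conditions: DMP, CH2Cl2, 0 °C → rt
Reagents that add atoms: none
Why: Dess–Martin oxidation of the doubly benzylic secondary alcohol runs under near-neutral conditions that should leave the methoxymethyl acetal and the benzyl ether untouched.

Step 4
Reactants: 6 [4-(benzyloxy)phenyl][2,6-dimethoxy-4-(methoxymethoxy)phenyl]methanone
Product: 7 2-{1-[4-(benzyloxy)phenyl]ethenyl}-1,3-dimethoxy-5-(methoxymethoxy)benzene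
Conditions: Ph3PCH3Br, KOtBu, THF, 0 → 65 °C
Reagents that add atoms: methyltriphenylphosphonium bromide, C[P+](c1ccccc1)(c1ccccc1)c1ccccc1.[Br-]
Why: Wittig methylenation with the small non-stabilised ylide should still reach the carbonyl of the non-enolisable, ortho-disubstituted benzophenone on heating and gives the 1,1-diarylethene.

Step 5
Reactants: 7 2-{1-[4-(benzyloxy)phenyl]ethenyl}-1,3-dimethoxy-5-(methoxymethoxy)benzene
Product: 8 2-{(1R)-1-[4-(benzyloxy)phenyl]ethyl}-1,3-dimethoxy-5-(methoxymethoxy)benzene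
Conditions: H2 (5 bar), [Ir(cod)((S)-tBu-PHOX)]BArF (2 mol %), CH2Cl2, rt
Reagents that add atoms: none
Why: Iridium-catalysed asymmetric hydrogenation of an unfunctionalised 1,1-diarylethene; the 2,6-dimethoxyaryl ring is forced perpendicular to the alkene while the 4-benzyloxyphenyl ring stays coplanar, so the chiral P,N ligand can tell the two aryl groups apart and hydrogen should add to one enantioface to set the (R)-centre, the homogeneous catalyst leaving the benzyl ether intact.

Step 6
Reactants: 8 2-{(1R)-1-[4-(benzyloxy)phenyl]ethyl}-1,3-dimethoxy-5-(methoxymethoxy)benzene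
Product: 10 1-{3-[(1R)-1-(4-benzyloxyphenyl)ethyl]-2,4-dimethoxy-6-(methoxymethoxy)phenyl}ethan-1-one, via ring-lithiated diarylethane 9 (not isolated)
Conditions: n-BuLi, THF, 0 °C; then MeC(O)N(OMe)Me, −78 °C → rt; H2O
Reagents that add atoms: N-methoxy-N-methylacetamide, CC(=O)N(C)OC
Why: Directed ortho-metalation places lithium on the carbon flanked by the OMOM and OMe groups (the two such positions are equivalent by rotation about the aryl–CH bond) and the Weinreb ketone synthesis stops at the methyl ketone through its chelated tetrahedral intermediate; the tertiary benzylic C–H is shielded by two ortho methoxy groups and should not be deprotonated, so the stereocentre is kept.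

Step 7
Reactants: 10 1-{3-[(1R)-1-(4-benzyloxyphenyl)ethyl]-2,4-dimethoxy-6-(methoxymethoxy)phenyl}ethan-1-one; 11 4-(benzyloxy)benzaldehyde
Product: 12 (2E)-3-[4-(benzyloxy)phenyl]-1-{3-[(1R)-1-(4-benzyloxyphenyl)ethyl]-2,4-dimethoxy-6-(methoxymethoxy)phenyl}prop-2-en-1-one
Conditions: KOH, EtOH/THF, rt
Reagents that add atoms: none
Why: Claisen–Schmidt condensation of the methyl ketone enolate with the non-enolisable aldehyde, followed by E1cB loss of water, should give the thermodynamically preferred E-chalcone, as is routine for 2'-(methoxymethoxy)-6'-methoxyacetophenones.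

Step 8
Reactants: 12 (2E)-3-[4-(benzyloxy)phenyl]-1-{3-[(1R)-1-(4-benzyloxyphenyl)ethyl]-2,4-dimethoxy-6-(methoxymethoxy)phenyl}prop-2-en-1-one
Product: 13 {(2R,3S)-3-[4-(benzyloxy)phenyl]oxiran-2-yl}{3-[(1R)-1-(4-benzyloxyphenyl)ethyl]-2,4-dimethoxy-6-(methoxymethoxy)phenyl}methanone
Conditions: poly-L-leucine, urea·H2O2, DBU, THF, rt
Reagents that add atoms: urea–hydrogen peroxide, OO.NC(N)=O
Why: Juliá–Colonna epoxidation, in which hydroperoxide adds to the enone held at the N-terminus of the helical polypeptide and the peroxy enolate closes to the trans epoxide, should set both epoxide carbons as (αR,βS) under catalyst control; the remote (R)-centre should not interfere, and any minor epoxide is a diastereomer that can be removed.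

Step 9
Reactants: 13 {(2R,3S)-3-[4-(benzyloxy)phenyl]oxiran-2-yl}{3-[(1R)-1-(4-benzyloxyphenyl)ethyl]-2,4-dimethoxy-6-(methoxymethoxy)phenyl}methanone
Product: 15 (2R,3R)-2-[4-(benzyloxy)phenyl]-6-{(1R)-1-[4-(benzyloxy)phenyl]ethyl}-3-hydroxy-5,7-dimethoxy-2,3-dihydro-4H-chromen-4-one, via free 2'-phenol epoxide 14 (not isolated)
Conditions: HCl (1 M), MeOH/THF, 50 °C
Reagents that add atoms: none
Why: Acid-catalysed acetal exchange with methanol strips the methoxymethyl group from O1, and the liberated C8a phenol attacks the protonated epoxide at the benzylic carbon from the face opposite the departing oxygen, forming O1–C2 and leaving the former epoxide oxygen as the C3 hydroxyl. The closest known reaction type is the acid-induced cyclisation of 2'-(methoxymethoxy)chalcone epoxides to trans-3-hydroxyflavanones. Ring C closes in a 6-endo-tet mode because positive charge develops at C2, where the 4-benzyloxyphenyl ring stabilises it, and not at C3 next to the carbonyl, so the 5-exo path to a benzofuranone is disfavoured. The new C2 centre is set by stereospecific inversion of the (βS) epoxide carbon while C3 keeps the configuration installed in step 8, giving the trans (2R,3R) pair; should the opening become cation-like, the fixed C3 centre still steers closure to the trans-diequatorial product. The step needs 6-endo over 5-exo opening and attack by O1 in preference to O5: the electron-rich ring B secures the first and the O5 methyl ether the second, while dilute acid at moderate temperature limits capture of C2 by methanol and aryl migration.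

Step 10
Reactants: 15 (2R,3R)-2-[4-(benzyloxy)phenyl]-6-{(1R)-1-[4-(benzyloxy)phenyl]ethyl}-3-hydroxy-5,7-dimethoxy-2,3-dihydro-4H-chromen-4-one
Product: 17 (2R,3R)-3,5-dihydroxy-2-(4-hydroxyphenyl)-6-[(1R)-1-(4-hydroxyphenyl)ethyl]-7-methoxy-2,3-dihydro-4H-chromen-4-one, via debenzylated 5,7-dimethyl ether 16 (not isolated)
Conditions: BCl3, C6HMe5, CH2Cl2, −78 → 0 °C; then H2O
Reagents that add atoms: none
Why: Boron trichloride dealkylation should first cleave the two aryl benzyl ethers at low temperature, pentamethylbenzene trapping the benzyl cation by Friedel–Crafts alkylation so that the electron-rich rings are not benzylated, and on warming the boron chelate between the C4 carbonyl and O5 should deliver chloride to the O5 methyl only, leaving the unchelated O7 methyl ether and the three stereocentres untouched.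

Compound list
1 | 4-hydroxy-2,6-dimethoxybenzaldehyde | COc1cc(O)cc(OC)c1C=O | starting material
2 | 2,6-dimethoxy-4-(methoxymethoxy)benzaldehyde | COCOc1cc(OC)c(C=O)c(OC)c1 | intermediate
3 | 1-(benzyloxy)-4-bromobenzene | Brc1ccc(OCc2ccccc2)cc1 | starting material
4 | [4-(benzyloxy)phenyl]lithium | [Li]c1ccc(OCc2ccccc2)cc1 | intermediate
5 | racemic [4-(benzyloxy)phenyl][2,6-dimethoxy-4-(methoxymethoxy)phenyl]methanol | COCOc1cc(OC)c(C(O)c2ccc(OCc3ccccc3)cc2)c(OC)c1 | intermediate
6 | [4-(benzyloxy)phenyl][2,6-dimethoxy-4-(methoxymethoxy)phenyl]methanone | COCOc1cc(OC)c(C(=O)c2ccc(OCc3ccccc3)cc2)c(OC)c1 | intermediate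
7 | 2-{1-[4-(benzyloxy)phenyl]ethenyl}-1,3-dimethoxy-5-(methoxymethoxy)benzene | COCOc1cc(OC)c(C(=C)c2ccc(OCc3ccccc3)cc2)c(OC)c1 | intermediate
8 | 2-{(1R)-1-[4-(benzyloxy)phenyl]ethyl}-1,3-dimethoxy-5-(methoxymethoxy)benzene | COCOc1cc(OC)c([C@H](C)c2ccc(OCc3ccccc3)cc2)c(OC)c1 | intermediate
9 | {3-[(1R)-1-(4-benzyloxyphenyl)ethyl]-2,4-dimethoxy-6-(methoxymethoxy)phenyl}lithium | COCOc1cc(OC)c([C@H](C)c2ccc(OCc3ccccc3)cc2)c(OC)c1[Li] | intermediate
10 | 1-{3-[(1R)-1-(4-benzyloxyphenyl)ethyl]-2,4-dimethoxy-6-(methoxymethoxy)phenyl}ethan-1-one | COCOc1cc(OC)c([C@H](C)c2ccc(OCc3ccccc3)cc2)c(OC)c1C(C)=O | intermediate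
11 | 4-(benzyloxy)benzaldehyde | O=Cc1ccc(OCc2ccccc2)cc1 | starting material
12 | (2E)-3-[4-(benzyloxy)phenyl]-1-{3-[(1R)-1-(4-benzyloxyphenyl)ethyl]-2,4-dimethoxy-6-(methoxymethoxy)phenyl}prop-2-en-1-one | COCOc1cc(OC)c([C@H](C)c2ccc(OCc3ccccc3)cc2)c(OC)c1C(=O)/C=C/c1ccc(OCc2ccccc2)cc1 | intermediate
13 | {(2R,3S)-3-[4-(benzyloxy)phenyl]oxiran-2-yl}{3-[(1R)-1-(4-benzyloxyphenyl)ethyl]-2,4-dimethoxy-6-(methoxymethoxy)phenyl}methanone | COc1cc(OCOC)c(C(=O)[C@@H]2O[C@H]2c2ccc(OCc3ccccc3)cc2)c(OC)c1[C@H](C)c1ccc(OCc2ccccc2)cc1 | intermediate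
14 | {(2R,3S)-3-[4-(benzyloxy)phenyl]oxiran-2-yl}{3-[(1R)-1-(4-benzyloxyphenyl)ethyl]-6-hydroxy-2,4-dimethoxyphenyl}methanone | COc1cc(O)c(C(=O)[C@@H]2O[C@H]2c2ccc(OCc3ccccc3)cc2)c(OC)c1[C@H](C)c1ccc(OCc2ccccc2)cc1 | intermediate
15 | (2R,3R)-2-[4-(benzyloxy)phenyl]-6-{(1R)-1-[4-(benzyloxy)phenyl]ethyl}-3-hydroxy-5,7-dimethoxy-2,3-dihydro-4H-chromen-4-one | COc1cc2c(c(OC)c1[C@H](C)c1ccc(OCc3ccccc3)cc1)C(=O)[C@H](O)[C@@H](c1ccc(OCc3ccccc3)cc1)O2 | intermediate
16 | (2R,3R)-3-hydroxy-2-(4-hydroxyphenyl)-6-[(1R)-1-(4-hydroxyphenyl)ethyl]-5,7-dimethoxy-2,3-dihydro-4H-chromen-4-one (boron-bound in the flask, drawn as the free phenol) | COc1cc2c(c(OC)c1[C@H](C)c1ccc(O)cc1)C(=O)[C@H](O)[C@@H](c1ccc(O)cc1)O2 | intermediate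
17 | (2R,3R)-3,5-dihydroxy-2-(4-hydroxyphenyl)-6-[(1R)-1-(4-hydroxyphenyl)ethyl]-7-methoxy-2,3-dihydro-4H-chromen-4-one | COc1cc2c(c(O)c1[C@H](C)c1ccc(O)cc1)C(=O)[C@H](O)[C@@H](c1ccc(O)cc1)O2 | target

Total step count: 10
Longest linear sequence: 10 steps (1 → 17); compounds 3 and 11 enter as purchased materials.

Steps most likely to fail

Step 9. The epoxide may ionise before the phenol is free, so that methanol captures the benzylic position, the aryl group migrates, or closure turns 5-exo; each would cost yield and stereospecificity.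

Step 8. Turnover may be slow and facial control incomplete, because the 2',6'-dioxygenated aroyl group is twisted out of conjugation and may bind poorly to the peptide helix. The fallback gives up catalyst control and uses the stereocentre already present; it sets out from 12. Weitz–Scheffer epoxidation (H2O2, NaOH, MeOH/THF) should give 13 together with its diastereomer {(2S,3R)-3-[4-(benzyloxy)phenyl]oxiran-2-yl}{3-[(1R)-1-(4-benzyloxyphenyl)ethyl]-2,4-dimethoxy-6-(methoxymethoxy)phenyl}methanone F1. The mixture would be treated as in step 9. F1 should pass through its free phenol {(2S,3R)-3-[4-(benzyloxy)phenyl]oxiran-2-yl}{3-[(1R)-1-(4-benzyloxyphenyl)ethyl]-6-hydroxy-2,4-dimethoxyphenyl}methanone F2 to (2S,3S)-2-[4-(benzyloxy)phenyl]-6-{(1R)-1-[4-(benzyloxy)phenyl]ethyl}-3-hydroxy-5,7-dimethoxy-2,3-dihydro-4H-chromen-4-one F3. F3 is a diastereomer of 15 and would be removed by preparative HPLC or crystallisation. The route is rejoined at 15.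

Step 5. The catalyst may discriminate poorly between the two aryl groups, or acidic iridium hydride species may oligomerise the electron-rich alkene. The fallback replaces asymmetric catalysis by resolution and sets out from 7. Hydrogenation with the achiral catalyst [Ir(cod)(PCy3)(py)]PF6 in CH2Cl2 should give 8 as a racemate with 2-{(1S)-1-[4-(benzyloxy)phenyl]ethyl}-1,3-dimethoxy-5-(methoxymethoxy)benzene F4. Preparative chromatography on a polysaccharide chiral stationary phase would then separate the two. The route is rejoined at 8.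

Further compounds
F1 | step 8 | {(2S,3R)-3-[4-(benzyloxy)phenyl]oxiran-2-yl}{3-[(1R)-1-(4-benzyloxyphenyl)ethyl]-2,4-dimethoxy-6-(methoxymethoxy)phenyl}methanone | COc1cc(OCOC)c(C(=O)[C@H]2O[C@@H]2c2ccc(OCc3ccccc3)cc2)c(OC)c1[C@H](C)c1ccc(OCc2ccccc2)cc1
F2 | step 8 | {(2S,3R)-3-[4-(benzyloxy)phenyl]oxiran-2-yl}{3-[(1R)-1-(4-benzyloxyphenyl)ethyl]-6-hydroxy-2,4-dimethoxyphenyl}methanone | COc1cc(O)c(C(=O)[C@H]2O[C@@H]2c2ccc(OCc3ccccc3)cc2)c(OC)c1[C@H](C)c1ccc(OCc2ccccc2)cc1
F3 | step 8 | (2S,3S)-2-[4-(benzyloxy)phenyl]-6-{(1R)-1-[4-(benzyloxy)phenyl]ethyl}-3-hydroxy-5,7-dimethoxy-2,3-dihydro-4H-chromen-4-one | COc1cc2c(c(OC)c1[C@H](C)c1ccc(OCc3ccccc3)cc1)C(=O)[C@@H](O)[C@H](c1ccc(OCc3ccccc3)cc1)O2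
F4 | step 5 | 2-{(1S)-1-[4-(benzyloxy)phenyl]ethyl}-1,3-dimethoxy-5-(methoxymethoxy)benzene | COCOc1cc(OC)c([C@@H](C)c2ccc(OCc3ccccc3)cc2)c(OC)c1
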